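**Retrosynthetic overview**

1. The target (cyclohepta[b]furan numbering) is traced back to silyl-protected alcohol 22 (angelate ester, two silyl ethers removed); 22 comes from butenolide 20, whose two ring alkenes (C3=C3a and C5=C6) are hydrogenated together.
2. The lactone ring is disconnected at C3=C3a (intramolecular Horner–Wadsworth–Emmons) and at the C8a–O ester bond, back to an α-hydroxy ketone made by Rubottom oxidation of a C3a silyl enol ether. The C7 side chain comes from a Weinreb amide plus a chiral-pool C3 organolithium, and the C7–OH from enolate hydroxylation.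
3. The carbocycle is then a cyclohepta-1,4-diene (C5=C6 and C3a=C8a), which is opened at C4–C5 and C7–C8 into a four-carbon 1-alkoxy-3-siloxy diene (C8, C8a, C3a, C4) and a three-carbon alkenylcarbene (C5, C6, C7) by a carbene cyclopropanation/Cope sequence, a formal (4+3) cycloaddition.
4. Enabling feature: in the seven-membered ring the only two adjacent CH2 groups (C4, C5) lie opposite the vicinally oxygenated C7–C8 bond, and the carbons in between (C6 on one side, C3a/C8a on the other) can each carry a double bond. The ring is therefore a masked cis-dialkenylcyclopropane, with the C8 and C3a oxygens supplied by the diene and the C6 methyl and C7 acyl group by the carbene.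
5. Ring order: seven-membered carbocycle first (step 4), γ-lactone second (step 11).

Key step: step 4

Assumption: Rh2(S-BTPCP)4 is taken to give the (1R,2S)-cyclopropane 7 in step 4; if the opposite sense of induction is found, Rh2(R-BTPCP)4 is used instead.

**Route**

Step 1
Reactants: 1 but-3-yn-2-one
Product: 2 (3E)-4-[(4-methoxyphenyl)methoxy]but-3-en-2-one
Conditions: 4-methoxybenzyl alcohol, DABCO (10 mol %), CH2Cl2, 0 → 23 °C
Reagents that add atoms: 4-methoxybenzyl alcohol (COc1ccc(CO)cc1)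
Why: Amine-catalysed oxa-Michael addition of an alcohol to an ynone should give the (E)-β-alkoxy enone; no stereocenter is formed.

Step 2
Reactants: 2 (3E)-4-[(4-methoxyphenyl)methoxy]but-3-en-2-one
Product: 3 triethyl({(3E)-4-[(4-methoxyphenyl)methoxy]buta-1,3-dien-2-yl}oxy)silane
Conditions: TESOTf, Et3N, Et2O, −78 → 0 °C
Reagents that add atoms: triethylsilyl trifluoromethanesulfonate (CC[Si](CC)(CC)OS(=O)(=O)C(F)(F)F)
Why: Soft enolisation of the methyl ketone (silyl enol ether formation) should give the 2-siloxy diene, as in the preparation of Danishefsky-type dienes.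

Step 3
Reactants: 4 ethyl (2E)-3-methyl-4-oxobut-2-enoate
Product: 5 ethyl (2E,4E)-3-methyl-4-({[2-(trifluoromethyl)phenyl]sulfonyl}hydrazinylidene)but-2-enoate
Conditions: 2-(trifluoromethyl)benzenesulfonohydrazide, MeOH, 23 °C
Reagents that add atoms: 2-(trifluoromethyl)benzenesulfonohydrazide (NNS(=O)(=O)c1ccccc1C(F)(F)F)
Why: Hydrazone formation at the aldehyde should leave the E-configured conjugated alkene untouched.

Step 4
Reactants: 5 ethyl (2E,4E)-3-methyl-4-({[2-(trifluoromethyl)phenyl]sulfonyl}hydrazinylidene)but-2-enoate; 3 triethyl({(3E)-4-[(4-methoxyphenyl)methoxy]buta-1,3-dien-2-yl}oxy)silane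
Product: 8 ethyl (1R,7S)-7-[(4-methoxyphenyl)methoxy]-2-methyl-5-(triethylsilyloxy)cyclohepta-2,5-diene-1-carboxylate, via vinyl diazo ester 6 (not isolated), via cis-dialkenylcyclopropane 7 (not isolated)
Conditions: NaH, CH2Cl2, −40 °C; then 3 (2 equiv), Rh2(S-BTPCP)4 (1 mol %), −40 → 23 °C; then 40 °C
Reagents that add atoms: none
Why: Base converts the sulfonylhydrazone into vinyl diazo ester 6 (Bamford–Stevens), the dirhodium catalyst turns 6 into an electrophilic alkenylcarbene that cyclopropanates the terminal silyl enol ether C=C of diene 3, and the cis-1,2-dialkenylcyclopropane 7 then undergoes a [3,3]-sigmatropic (Cope) rearrangement, so that the C3–C4 and C1–C7 bonds of 8 form in one operation (formal (4+3) cycloaddition). The closest known reactions are the tandem cyclopropanation/Cope rearrangement of rhodium vinylcarbenes with oxygenated dienes and the (4+3) cycloaddition of alkenyl N-sulfonylhydrazones with 1,3-dienes. The three-membered ring closes by concerted (2+1) carbene addition, and the seven-membered ring arises by ring expansion of the cyclopropane through a boat transition state with both alkenyl groups over the ring. Because both migrating alkenes are E, the boat places the C7 ether oxygen and the C1 ester on the same face (C1/C7 cis); the absolute configuration at C7 is that of the cyclopropane, fixed when the chiral carboxylate ligands select one face of the enol ether, and is passed on stereospecifically. The step needs site selectivity (the 2-siloxy alkene of 3 is the most electron-rich and the only 1,1-disubstituted one, whereas the (E)-1,2-disubstituted enol ether is a poor carbene acceptor), a cis arrangement of the alkenyl groups (the siloxy-substituted trans isomer can epimerise on gentle warming and then rearrange) and a fast Cope step (donor siloxy group on the ring, only hydrogens in the inward Z positions).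

Step 5
Reactants: 8 ethyl (1R,7S)-7-[(4-methoxyphenyl)methoxy]-2-methyl-5-(triethylsilyloxy)cyclohepta-2,5-diene-1-carboxylate
Product: 9 ethyl (1S,7S)-1-hydroxy-7-[(4-methoxyphenyl)methoxy]-2-methyl-5-(triethylsilyloxy)cyclohepta-2,5-diene-1-carboxylate
Conditions: KN(SiMe3)2, THF, −78 °C; then 2-(phenylsulfonyl)-3-phenyloxaziridine, −78 °C; NH4Cl (aq.)
Reagents that add atoms: 2-(phenylsulfonyl)-3-phenyloxaziridine (O=S(=O)(c1ccccc1)N1OC1c1ccccc1)
Why: Davis enolate hydroxylation: the ester enolate should react at C1 on the face anti to the adjacent C7 benzylic ether, which places the new tertiary OH trans to the C7–O bond and leaves the ester cis to it.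

Step 6
Reactants: 9 ethyl (1S,7S)-1-hydroxy-7-[(4-methoxyphenyl)methoxy]-2-methyl-5-(triethylsilyloxy)cyclohepta-2,5-diene-1-carboxylate
Product: 10 (1S,7S)-1-hydroxy-N-methoxy-7-[(4-methoxyphenyl)methoxy]-N,2-dimethyl-5-(triethylsilyloxy)cyclohepta-2,5-diene-1-carboxamide
Conditions: MeNH(OMe)·HCl, i-PrMgCl, THF, −20 → 0 °C
Reagents that add atoms: N,O-dimethylhydroxylamine hydrochloride (CNOC.Cl)
Why: Weinreb amide formation by aminolysis of the ester with the chloromagnesium amide, helped by chelation to the neighbouring magnesium alkoxide; basic conditions keep the acid-sensitive enol ether intact.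

Step 7
Reactants: 10 (1S,7S)-1-hydroxy-N-methoxy-7-[(4-methoxyphenyl)methoxy]-N,2-dimethyl-5-(triethylsilyloxy)cyclohepta-2,5-diene-1-carboxamide; 11 (2R)-1-chloropropan-2-ol
Product: 13 (3R)-3-hydroxy-1-[(1S,7S)-1-hydroxy-7-[(4-methoxyphenyl)methoxy]-2-methyl-5-(triethylsilyloxy)cyclohepta-2,5-dien-1-yl]butan-1-one, via dilithio reagent 12 (not isolated)
Conditions: 11, n-BuLi, THF, −78 °C; Li, 4,4′-di-tert-butylbiphenyl (5 mol %), −78 °C; then 10 (pre-treated with LiN(SiMe3)2), −78 → −50 °C; NH4Cl (aq.)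
Reagents that add atoms: n-butyllithium ([Li]CCCC) and lithium ([Li]), which supply the lithium atoms of 12
Why: Reductive chlorine–lithium exchange on the lithium alkoxide gives a β-oxido organolithium that should add once to the Weinreb amide (chelated tetrahedral intermediate, no over-addition); the carbinol stereocenter comes unchanged from the chiral pool.

Step 8
Reactants: 13 (3R)-3-hydroxy-1-[(1S,7S)-1-hydroxy-7-[(4-methoxyphenyl)methoxy]-2-methyl-5-(triethylsilyloxy)cyclohepta-2,5-dien-1-yl]butan-1-one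
Product: 15 (3R)-3-(tert-butyldimethylsilyloxy)-1-[(1S,7S)-7-[(4-methoxyphenyl)methoxy]-2-methyl-1,5-bis(triethylsilyloxy)cyclohepta-2,5-dien-1-yl]butan-1-one, via mono-silyl ether 14 (not isolated)
Conditions: TBSCl, imidazole, CH2Cl2, 23 °C; then 2,6-lutidine, TESOTf, −78 → 0 °C
Reagents that add atoms: tert-butyldimethylsilyl chloride (CC(C)(C)[Si](C)(C)Cl); triethylsilyl trifluoromethanesulfonate (CC[Si](CC)(CC)OS(=O)(=O)C(F)(F)F)
Why: Silyl ether formation: the silyl chloride should take only the secondary alcohol, and the more reactive silyl triflate then caps the tertiary one, which must not direct the later hydrogenation.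

Step 9
Reactants: 15 (3R)-3-(tert-butyldimethylsilyloxy)-1-[(1S,7S)-7-[(4-methoxyphenyl)methoxy]-2-methyl-1,5-bis(triethylsilyloxy)cyclohepta-2,5-dien-1-yl]butan-1-one
Product: 17 (2S,3S,4S)-4-[(3R)-3-(tert-butyldimethylsilyloxy)butanoyl]-2-hydroxy-3-[(4-methoxyphenyl)methoxy]-5-methyl-4-(triethylsilyloxy)cyclohept-5-en-1-one, via siloxy epoxide 16 (not isolated)
Conditions: DMDO (1.05 equiv), acetone/CH2Cl2, −78 → −40 °C; then PPTS (cat.), MeOH, 0 °C
Reagents that add atoms: dimethyldioxirane (CC1(C)OO1)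
Why: Rubottom oxidation: the dioxirane should epoxidise the electron-rich silyl enol ether, in preference to the trisubstituted alkene, on the face anti to the allylic C–O substituent; brief methanolysis of the siloxy epoxide gives the α-hydroxy ketone with the new OH trans to the neighbouring ether.

Step 10
Reactants: 17 (2S,3S,4S)-4-[(3R)-3-(tert-butyldimethylsilyloxy)butanoyl]-2-hydroxy-3-[(4-methoxyphenyl)methoxy]-5-methyl-4-(triethylsilyloxy)cyclohept-5-en-1-one; 18 2-(diethoxyphosphoryl)propanoic acid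
Product: 19 (1S,6S,7S)-6-[(3R)-3-(tert-butyldimethylsilyloxy)butanoyl]-7-[(4-methoxyphenyl)methoxy]-5-methyl-2-oxo-6-(triethylsilyloxy)cyclohept-4-en-1-yl 2-(diethoxyphosphoryl)propanoate (both epimers at the phosphonate carbon)
Conditions: 18, DCC, DMAP (cat.), CH2Cl2, 0 → 23 °C
Reagents that add atoms: none
Why: Steglich esterification of the only free hydroxyl group.

Step 11
Reactants: 19 (1S,6S,7S)-6-[(3R)-3-(tert-butyldimethylsilyloxy)butanoyl]-7-[(4-methoxyphenyl)methoxy]-5-methyl-2-oxo-6-(triethylsilyloxy)cyclohept-4-en-1-yl 2-(diethoxyphosphoryl)propanoate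
Product: 20 (7S,8S,8aR)-7-[(3R)-3-(tert-butyldimethylsilyloxy)butanoyl]-8-[(4-methoxyphenyl)methoxy]-3,6-dimethyl-7-(triethylsilyloxy)-4,7,8,8a-tetrahydro-2H-cyclohepta[b]furan-2-one
Conditions: LiCl, i-Pr2NEt, MeCN, 23 °C
Reagents that add atoms: none
Why: Intramolecular Horner–Wadsworth–Emmons olefination under Masamune–Roush conditions should close the butenolide onto the adjacent ring ketone through a five-membered transition ring; the mild base limits epimerisation at the acyloxy carbon.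

Step 12
Reactants: 20 (7S,8S,8aR)-7-[(3R)-3-(tert-butyldimethylsilyloxy)butanoyl]-8-[(4-methoxyphenyl)methoxy]-3,6-dimethyl-7-(triethylsilyloxy)-4,7,8,8a-tetrahydro-2H-cyclohepta[b]furan-2-one
Product: 21 (7S,8S,8aR)-7-[(3R)-3-(tert-butyldimethylsilyloxy)butanoyl]-8-hydroxy-3,6-dimethyl-7-(triethylsilyloxy)-4,7,8,8a-tetrahydro-2H-cyclohepta[b]furan-2-one
Conditions: DDQ, CH2Cl2/pH 7 buffer, 0 °C
Reagents that add atoms: none
Why: Oxidative cleavage of the 4-methoxybenzyl ether by DDQ frees the C8 hydroxyl without touching the silyl ethers or alkenes.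

Step 13
Reactants: 21 (7S,8S,8aR)-7-[(3R)-3-(tert-butyldimethylsilyloxy)butanoyl]-8-hydroxy-3,6-dimethyl-7-(triethylsilyloxy)-4,7,8,8a-tetrahydro-2H-cyclohepta[b]furan-2-one
Product: 22 (3R,3aS,6S,7S,8S,8aR)-7-[(3R)-3-(tert-butyldimethylsilyloxy)butanoyl]-8-hydroxy-3,6-dimethyl-7-(triethylsilyloxy)octahydro-2H-cyclohepta[b]furan-2-one
Conditions: H2 (4 atm), [Ir(cod)(PCy3)(py)]PF6 (10 mol %), CH2Cl2, 23 °C
Reagents that add atoms: none
Why: Hydroxyl-directed hydrogenation with the cationic iridium catalyst should deliver H2 to both ring alkenes from the face of the free C8–OH, which is also the convex face of the butenolide and is opposite the bulky C7 silyl ether; this sets C6 (methyl cis to C7–O), C3a (cis ring fusion) and C3 (H cis to H-3a).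

Step 14
Reactants: 22 (3R,3aS,6S,7S,8S,8aR)-7-[(3R)-3-(tert-butyldimethylsilyloxy)butanoyl]-8-hydroxy-3,6-dimethyl-7-(triethylsilyloxy)octahydro-2H-cyclohepta[b]furan-2-one; 23 (2Z)-2-methylbut-2-enoic acid (angelic acid)
Product: 25 (3R,3aS,6S,7S,8S,8aR)-7-[(3R)-3-(tert-butyldimethylsilyloxy)butanoyl]-3,6-dimethyl-2-oxo-7-(triethylsilyloxy)octahydro-2H-cyclohepta[b]furan-8-yl (2Z)-2-methylbut-2-enoate, via mixed anhydride 24 (not isolated)
Conditions: 23, 2,4,6-trichlorobenzoyl chloride, Et3N, toluene, 23 °C; then 22, toluene, 80 °C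
Reagents that add atoms: 2,4,6-trichlorobenzoyl chloride (O=C(Cl)c1c(Cl)cc(Cl)cc1Cl), which supplies the aroyl part of 24
Why: Yamaguchi-type acylation with the preformed mixed anhydride, run without DMAP so that the Z alkene does not isomerise to the tiglate.

Step 15
Reactants: 25 (3R,3aS,6S,7S,8S,8aR)-7-[(3R)-3-(tert-butyldimethylsilyloxy)butanoyl]-3,6-dimethyl-2-oxo-7-(triethylsilyloxy)octahydro-2H-cyclohepta[b]furan-8-yl (2Z)-2-methylbut-2-enoate
Product: 26 (3R,3aS,6S,7S,8S,8aR)-7-hydroxy-7-[(3R)-3-hydroxybutanoyl]-3,6-dimethyl-2-oxooctahydro-2H-cyclohepta[b]furan-8-yl (2Z)-2-methylbut-2-enoate (CNP0321985.1)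
Conditions: HF·pyridine, pyridine/THF, 0 → 23 °C
Reagents that add atoms: none
Why: Fluoride-mediated desilylation should remove both silyl ethers under buffered conditions that spare the angelate, the lactone and the β-acyloxy ketone.

**Compound list**

1 | but-3-yn-2-one | CC(=O)C#C | starting material
2 | (3E)-4-[(4-methoxyphenyl)methoxy]but-3-en-2-one | COc1ccc(CO/C=C/C(C)=O)cc1 | intermediate
3 | triethyl({(3E)-4-[(4-methoxyphenyl)methoxy]buta-1,3-dien-2-yl}oxy)silane | COc1ccc(CO/C=C/C(=C)O[Si](CC)(CC)CC)cc1 | intermediate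
4 | ethyl (2E)-3-methyl-4-oxobut-2-enoate | CCOC(=O)/C=C(\C)C=O | starting material
5 | ethyl (2E,4E)-3-methyl-4-({[2-(trifluoromethyl)phenyl]sulfonyl}hydrazinylidene)but-2-enoate | CCOC(=O)/C=C(\C)/C=N/NS(=O)(=O)c1ccccc1C(F)(F)F | intermediate
6 | ethyl (2E)-4-diazo-3-methylbut-2-enoate | CCOC(=O)/C=C(\C)C=[N+]=[N-] | intermediate
7 | ethyl (2E)-3-[(1R,2S)-2-{(E)-2-[(4-methoxyphenyl)methoxy]ethenyl}-2-(triethylsilyloxy)cyclopropyl]but-2-enoate (alkenyl groups cis) | CCOC(=O)/C=C(\C)[C@H]1C[C@@]1(O[Si](CC)(CC)CC)/C=C/OCc1ccc(OC)cc1 | intermediate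
8 | ethyl (1R,7S)-7-[(4-methoxyphenyl)methoxy]-2-methyl-5-(triethylsilyloxy)cyclohepta-2,5-diene-1-carboxylate | COc1ccc(CO[C@H]2C=C(O[Si](CC)(CC)CC)CC=C(C)[C@H]2C(=O)OCC)cc1 | intermediate
9 | ethyl (1S,7S)-1-hydroxy-7-[(4-methoxyphenyl)methoxy]-2-methyl-5-(triethylsilyloxy)cyclohepta-2,5-diene-1-carboxylate | COc1ccc(CO[C@H]2C=C(O[Si](CC)(CC)CC)CC=C(C)[C@@]2(O)C(=O)OCC)cc1 | intermediate
10 | (1S,7S)-1-hydroxy-N-methoxy-7-[(4-methoxyphenyl)methoxy]-N,2-dimethyl-5-(triethylsilyloxy)cyclohepta-2,5-diene-1-carboxamide | COc1ccc(CO[C@H]2C=C(O[Si](CC)(CC)CC)CC=C(C)[C@@]2(O)C(=O)N(C)OC)cc1 | intermediate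
11 | (2R)-1-chloropropan-2-ol | ClC[C@@H](C)O | starting material
12 | lithium (2R)-1-lithiopropan-2-olate | [Li]C[C@@H](C)O[Li] | intermediate
13 | (3R)-3-hydroxy-1-[(1S,7S)-1-hydroxy-7-[(4-methoxyphenyl)methoxy]-2-methyl-5-(triethylsilyloxy)cyclohepta-2,5-dien-1-yl]butan-1-one | COc1ccc(CO[C@H]2C=C(O[Si](CC)(CC)CC)CC=C(C)[C@@]2(O)C(=O)C[C@@H](C)O)cc1 | intermediate
14 | (3R)-3-(tert-butyldimethylsilyloxy)-1-[(1S,7S)-1-hydroxy-7-[(4-methoxyphenyl)methoxy]-2-methyl-5-(triethylsilyloxy)cyclohepta-2,5-dien-1-yl]butan-1-one | COc1ccc(CO[C@H]2C=C(O[Si](CC)(CC)CC)CC=C(C)[C@@]2(O)C(=O)C[C@@H](C)O[Si](C)(C)C(C)(C)C)cc1 | intermediate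
15 | (3R)-3-(tert-butyldimethylsilyloxy)-1-[(1S,7S)-7-[(4-methoxyphenyl)methoxy]-2-methyl-1,5-bis(triethylsilyloxy)cyclohepta-2,5-dien-1-yl]butan-1-one | COc1ccc(CO[C@H]2C=C(O[Si](CC)(CC)CC)CC=C(C)[C@@]2(O[Si](CC)(CC)CC)C(=O)C[C@@H](C)O[Si](C)(C)C(C)(C)C)cc1 | intermediate
16 | siloxy epoxide of 15 (oxirane across the former enol ether C=C, oxygen anti to the benzylic ether) | COc1ccc(CO[C@H]2[C@@H]3O[C@]3(O[Si](CC)(CC)CC)CC=C(C)[C@@]2(O[Si](CC)(CC)CC)C(=O)C[C@@H](C)O[Si](C)(C)C(C)(C)C)cc1 | intermediate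
17 | (2S,3S,4S)-4-[(3R)-3-(tert-butyldimethylsilyloxy)butanoyl]-2-hydroxy-3-[(4-methoxyphenyl)methoxy]-5-methyl-4-(triethylsilyloxy)cyclohept-5-en-1-one | COc1ccc(CO[C@H]2[C@H](O)C(=O)CC=C(C)[C@@]2(O[Si](CC)(CC)CC)C(=O)C[C@@H](C)O[Si](C)(C)C(C)(C)C)cc1 | intermediate
18 | 2-(diethoxyphosphoryl)propanoic acid | CCOP(=O)(OCC)C(C)C(O)=O | starting material
19 | (1S,6S,7S)-6-[(3R)-3-(tert-butyldimethylsilyloxy)butanoyl]-7-[(4-methoxyphenyl)methoxy]-5-methyl-2-oxo-6-(triethylsilyloxy)cyclohept-4-en-1-yl 2-(diethoxyphosphoryl)propanoate | COc1ccc(CO[C@H]2[C@H](OC(=O)C(C)P(=O)(OCC)OCC)C(=O)CC=C(C)[C@@]2(O[Si](CC)(CC)CC)C(=O)C[C@@H](C)O[Si](C)(C)C(C)(C)C)cc1 | intermediate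
20 | (7S,8S,8aR)-7-[(3R)-3-(tert-butyldimethylsilyloxy)butanoyl]-8-[(4-methoxyphenyl)methoxy]-3,6-dimethyl-7-(triethylsilyloxy)-4,7,8,8a-tetrahydro-2H-cyclohepta[b]furan-2-one | COc1ccc(CO[C@H]2[C@@H]3OC(=O)C(C)=C3CC=C(C)[C@@]2(O[Si](CC)(CC)CC)C(=O)C[C@@H](C)O[Si](C)(C)C(C)(C)C)cc1 | intermediate
21 | (7S,8S,8aR)-7-[(3R)-3-(tert-butyldimethylsilyloxy)butanoyl]-8-hydroxy-3,6-dimethyl-7-(triethylsilyloxy)-4,7,8,8a-tetrahydro-2H-cyclohepta[b]furan-2-one | O[C@H]1[C@@H]2OC(=O)C(C)=C2CC=C(C)[C@@]1(O[Si](CC)(CC)CC)C(=O)C[C@@H](C)O[Si](C)(C)C(C)(C)C | intermediate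
22 | (3R,3aS,6S,7S,8S,8aR)-7-[(3R)-3-(tert-butyldimethylsilyloxy)butanoyl]-8-hydroxy-3,6-dimethyl-7-(triethylsilyloxy)octahydro-2H-cyclohepta[b]furan-2-one | O[C@H]1[C@@H]2OC(=O)[C@H](C)[C@@H]2CC[C@H](C)[C@@]1(O[Si](CC)(CC)CC)C(=O)C[C@@H](C)O[Si](C)(C)C(C)(C)C | intermediate
23 | (2Z)-2-methylbut-2-enoic acid (angelic acid) | C/C=C(/C)C(O)=O | starting material
24 | (2Z)-2-methylbut-2-enoic 2,4,6-trichlorobenzoic anhydride | C/C=C(/C)C(=O)OC(=O)c1c(Cl)cc(Cl)cc1Cl | intermediate
25 | (3R,3aS,6S,7S,8S,8aR)-7-[(3R)-3-(tert-butyldimethylsilyloxy)butanoyl]-3,6-dimethyl-2-oxo-7-(triethylsilyloxy)octahydro-2H-cyclohepta[b]furan-8-yl (2Z)-2-methylbut-2-enoate | C/C=C(/C)C(=O)O[C@H]1[C@@H]2OC(=O)[C@H](C)[C@@H]2CC[C@H](C)[C@@]1(O[Si](CC)(CC)CC)C(=O)C[C@@H](C)O[Si](C)(C)C(C)(C)C | intermediate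
26 | (3R,3aS,6S,7S,8S,8aR)-7-hydroxy-7-[(3R)-3-hydroxybutanoyl]-3,6-dimethyl-2-oxooctahydro-2H-cyclohepta[b]furan-8-yl (2Z)-2-methylbut-2-enoate | C/C=C(/C)C(=O)O[C@H]1[C@@H]2OC(=O)[C@H](C)[C@@H]2CC[C@H](C)[C@@]1(O)C(=O)C[C@@H](C)O | target

**Step count and risks**

Total step count: 15. Longest linear sequence: 14 steps (steps 1, 2 and 4–15; step 3 is a one-step side branch).

Steps most likely to fail:

Step 4. The carbene carries only hydrogen on the carbene carbon, so face discrimination by the catalyst and cis/trans control in the cyclopropanation may be poor. Any trans-dialkenylcyclopropane must epimerise through a ring-opened, siloxy-stabilised intermediate before it can rearrange, and this would erode the enantiomeric purity. Competing 1,5-electrocyclisation of 6 to a pyrazole would lower the conversion. Fallback (resolution instead of asymmetric catalysis): starting from 5 and 3, the cycloaddition is run with the achiral catalyst Rh2(esp)2, which should give 8 together with its enantiomer ethyl (1S,7R)-7-[(4-methoxyphenyl)methoxy]-2-methyl-5-(triethylsilyloxy)cyclohepta-2,5-diene-1-carboxylate F1. The racemate is taken through steps 5 and 6, which also produce ethyl (1R,7R)-1-hydroxy-7-[(4-methoxyphenyl)methoxy]-2-methyl-5-(triethylsilyloxy)cyclohepta-2,5-diene-1-carboxylate F2 and (1R,7R)-1-hydroxy-N-methoxy-7-[(4-methoxyphenyl)methoxy]-N,2-dimethyl-5-(triethylsilyloxy)cyclohepta-2,5-diene-1-carboxamide F3. Addition of the enantiopure reagent 12 as in step 7 then gives 13 and its diastereomer (3R)-3-hydroxy-1-[(1R,7R)-1-hydroxy-7-[(4-methoxyphenyl)methoxy]-2-methyl-5-(triethylsilyloxy)cyclohepta-2,5-dien-1-yl]butan-1-one F4, which should be separable by chromatography. The route is rejoined at 13.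

Step 7. The β-oxido organolithium 12 eliminates above about −50 °C, while the Weinreb amide sits on a fully substituted carbon next to an alkoxide, so addition may be too slow and decomposition of the reagent may win. Fallback (catalyst-controlled carbinol instead of chiral-pool nucleophile): starting from 10, (E)-prop-1-enylmagnesium bromide should give the enone (2E)-1-[(1S,7S)-1-hydroxy-7-[(4-methoxyphenyl)methoxy]-2-methyl-5-(triethylsilyloxy)cyclohepta-2,5-dien-1-yl]but-2-en-1-one F5. Copper-catalysed enantioselective β-borylation (CuCl, NaOt-Bu, a Josiphos ligand of the hand that leads to the R carbinol, B2pin2, MeOH) should then give the β-boryl ketone (3R)-1-[(1S,7S)-1-hydroxy-7-[(4-methoxyphenyl)methoxy]-2-methyl-5-(triethylsilyloxy)cyclohepta-2,5-dien-1-yl]-3-(4,4,5,5-tetramethyl-1,3,2-dioxaborolan-2-yl)butan-1-one F6. Oxidation with NaBO3 (retention at carbon) returns to the route at 13.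

Step 13. The tetrasubstituted, electron-poor butenolide alkene may resist the iridium catalyst, and incomplete direction by the C8 hydroxyl would give poor facial selectivity at C6. Fallback (conjugate hydride reduction of the butenolide, then hydrogenation of the remaining alkene): starting from 21, [(Ph3P)CuH]6 should deliver hydride to C3a from the convex face and, after kinetic protonation at C3, give (3R,3aS,7S,8S,8aR)-7-[(3R)-3-(tert-butyldimethylsilyloxy)butanoyl]-8-hydroxy-3,6-dimethyl-7-(triethylsilyloxy)-3,3a,4,7,8,8a-hexahydro-2H-cyclohepta[b]furan-2-one F7 without touching the ketone. The isolated C5=C6 alkene of F7 is then hydrogenated with [Ir(cod)(PCy3)(py)]PF6 under direction of the C8 hydroxyl, rejoining the route at 22.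

Further compounds
F1 | step 4 | ethyl (1S,7R)-7-[(4-methoxyphenyl)methoxy]-2-methyl-5-(triethylsilyloxy)cyclohepta-2,5-diene-1-carboxylate | COc1ccc(CO[C@@H]2C=C(O[Si](CC)(CC)CC)CC=C(C)[C@@H]2C(=O)OCC)cc1
F2 | step 4 | ethyl (1R,7R)-1-hydroxy-7-[(4-methoxyphenyl)methoxy]-2-methyl-5-(triethylsilyloxy)cyclohepta-2,5-diene-1-carboxylate | COc1ccc(CO[C@@H]2C=C(O[Si](CC)(CC)CC)CC=C(C)[C@]2(O)C(=O)OCC)cc1
F3 | step 4 | (1R,7R)-1-hydroxy-N-methoxy-7-[(4-methoxyphenyl)methoxy]-N,2-dimethyl-5-(triethylsilyloxy)cyclohepta-2,5-diene-1-carboxamide | COc1ccc(CO[C@@H]2C=C(O[Si](CC)(CC)CC)CC=C(C)[C@]2(O)C(=O)N(C)OC)cc1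
F4 | step 4 | (3R)-3-hydroxy-1-[(1R,7R)-1-hydroxy-7-[(4-methoxyphenyl)methoxy]-2-methyl-5-(triethylsilyloxy)cyclohepta-2,5-dien-1-yl]butan-1-one | COc1ccc(CO[C@@H]2C=C(O[Si](CC)(CC)CC)CC=C(C)[C@]2(O)C(=O)C[C@@H](C)O)cc1
F5 | step 7 | (2E)-1-[(1S,7S)-1-hydroxy-7-[(4-methoxyphenyl)methoxy]-2-methyl-5-(triethylsilyloxy)cyclohepta-2,5-dien-1-yl]but-2-en-1-one | COc1ccc(CO[C@H]2C=C(O[Si](CC)(CC)CC)CC=C(C)[C@@]2(O)C(=O)/C=C/C)cc1
F6 | step 7 | (3R)-1-[(1S,7S)-1-hydroxy-7-[(4-methoxyphenyl)methoxy]-2-methyl-5-(triethylsilyloxy)cyclohepta-2,5-dien-1-yl]-3-(4,4,5,5-tetramethyl-1,3,2-dioxaborolan-2-yl)butan-1-one | COc1ccc(CO[C@H]2C=C(O[Si](CC)(CC)CC)CC=C(C)[C@@]2(O)C(=O)C[C@@H](C)B3OC(C)(C)C(C)(C)O3)cc1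
F7 | step 13 | (3R,3aS,7S,8S,8aR)-7-[(3R)-3-(tert-butyldimethylsilyloxy)butanoyl]-8-hydroxy-3,6-dimethyl-7-(triethylsilyloxy)-3,3a,4,7,8,8a-hexahydro-2H-cyclohepta[b]furan-2-one | O[C@H]1[C@@H]2OC(=O)[C@H](C)[C@@H]2CC=C(C)[C@@]1(O[Si](CC)(CC)CC)C(=O)C[C@@H](C)O[Si](C)(C)C(C)(C)C
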